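Take the flask as a ladder of rates, with J replacing ligands on D in steps: D to E, E to Q, Q to Z. I measured progress by the exposure, the integral of c_J over time.

the same everywhere: D 0.0010 M

| flask | J | G | remark | time |
|---|---|---|---|---|
| amber | 2.3 equiv | 0.050 mM | run made earlier |  |
| ochre | 4.4 equiv | 0.050 mM | run made earlier |  |
| maple | 3.00 equiv | 0.0500 mM |  | 4.0 min |
| oak | 2.00 equiv | 0.0500 mM |  | 4.0 min |

| run | time / min | L / % | D / % | Z / % | E / % | Q / % |
|---|---|---|---|---|---|---|
| amber | 0.333 | 0 | 52.5 | 0 | 45.9 | 2.3 |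
| amber | 0.667 | 0 | 27.6 | 5.3 | 63.7 | 3.0 |
| amber | 1.00 | 0 | 18.3 | 7.9 | 69.5 | 3.4 |
| amber | 2.00 | 0 | 6.9 | 19.9 | 70.7 | 3.7 |
| amber | 4.00 | 1.2 | 4.1 | 36.0 | 59.1 | 3.6 |
| ochre | 0.333 | 1.0 | 25.7 | 6.6 | 64.4 | 4.1 |
| ochre | 0.667 | 0 | 9.4 | 16.5 | 71.2 | 2.8 |
| ochre | 1.00 | 0.7 | 3.7 | 29.7 | 64.6 | 2.8 |
| ochre | 2.00 | 0.3 | 0 | 51.7 | 45.6 | 3.3 |
| ochre | 4.00 | 0 | 0 | 76.0 | 21.6 | 2.4 |

(scatter of a reading: 1 percentage point)

- which of these there is most of at the end, counted by the D in it, maple (D / Z / E / Q / L)
- which of these there is most of at the end, counted by the D in it, oak (D / Z / E / Q / L)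
- the largest of these amounts at the end, in percent of the D charged, maple
- the largest of these amounts at the end, in percent of the D charged, oak

On the balance of J, amber's c_J fell to 1.44 mM at 0.667 min. Its D reading there gave k_D of 1.03 mM⁻¹ min⁻¹. With D read as 0% in ochre, E then decayed between 2.00 min and 4.00 min, which gave k_E of 0.179 mM⁻¹ min⁻¹. Three equal, independent sites set the zero of the scale at a ratio of 1.50, but this selectivity factor read 5.75, higher than that zero.

At maple's charged J, the half-life of D is 0.224 min, shorter than the 1.29 min of E. So D goes first and E piles up. The top rung is Q, a steady-state intermediate: amber read 3.6% of it at 4.00 min, far less than the 36.0% of Z. So I treated E as passing almost straight to Z, which made the two about equal once E had fallen to half. E is born late by an exposure of 0.971 mM·min on average and then needs 3.87 mM·min to halve. Their sum is my crossing exposure 4.85 mM·min, the exposure at which I expected Z to overtake E.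

The forecast put maple's exposure at 6 and oak's at 3.5 mM min, on either side of my crossing. It named Z at 50% for maple, adding “Z leads, but only narrowly”, and E at 62% for oak.

Straight lines through the J left, 44.7% of its charge at 2.00 min and 31.1% at 4.00 min, gave maple 6.62 mM·min, above the crossing, and Z led with 52.2%. Oak's 3.89 mM·min stayed below it, and E led with 64.8%.

    D + J → X + E (k = 17.0 M⁻¹ s⁻¹)
    E + J → X + Q (k = 2.70 M⁻¹ s⁻¹)
    Q + J → X + Z (k = 59.0 M⁻¹ s⁻¹)
    Q + G → L (k = 16.0 M⁻¹ s⁻¹)

A neighbouring flask took maple's recipe with D at 2.5 × 10⁻⁴ M. Its J ended at 58.7% of its charge, so one straight line gave 2.38 mM·min, below 4.85 mM·min. There E held 70.6% and Z 15.4%.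

The earlier runs and the new flask were computed on assumed constants, noise included.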